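The readings are simulated with constants of no real substance; scatter was added.

Whatever happens in these flasks, the complex is conserved across its forms, and if each exchange frees one leaving ligand, as this reckoning assumes, then each incoming ligand bound stands for one leaving ligand freed. That turns a few readings into an estimate of the amounts nobody read.

in all of them: starting complex 0.20 M
- elm: incoming ligand 0.22 M; run made earlier
- larch: incoming ligand 0.44 M; run made earlier
- Tuesday's: incoming ligand 0.220 M; a single well-mixed tank run continuously and read at steady state, 12 min in it on average
- Wednesday's: incoming ligand 0.220 M (fed, over 12.0 min); all but incoming ligand at the start; incoming ligand goes in evenly over 12.0 min, the run ends at 12 min; time 12 min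
- Sunday's: incoming ligand 0.220 M; a closed flask charged with all of it at once and left for 12 min; time 12 min
- Thursday's: incoming ligand 0.220 M; one stirred flow tank at steady state, fed with the mixture as stated, mean residence time 120 min

| run | time / min | complex with one exchanged / % | complex with two exchanged / % | complex with three exchanged / % |
|---|---|---|---|---|
| elm | 0.500 | 15.9 | 0 | 0 |
| elm | 1.33 | 31.0 | 2.6 | 0 |
| elm | 3.00 | 41.5 | 1.5 | 0 |
| elm | 8.00 | 40.6 | 2.0 | 2.9 |
| larch | 0.417 | 26.1 | 1.3 | 2.5 |
| larch | 1.33 | 50.9 | 1.2 | 1.5 |
| larch | 2.50 | 54.5 | 1.5 | 0.6 |
| larch | 4.00 | 54.1 | 3.2 | 4.2 |

(scatter of a reading: 1 percentage point)

- the stated concentrations are those of everything mixed, before any reaction; amounts are the same in each set-up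
- the feed brings no volume worth counting
- the earlier runs were made in a closed, stirred flask

1. the set-up with the highest share of complex with one exchanged in all that became complex with one exchanged or complex with two exchanged or complex with three exchanged or complex with four exchanged, at the outlet or at the end ("none" if the first two lie within 2 percentage points) (Tuesday's / Wednesday's / Sunday's / Thursday's / none)
2. share of complex with one exchanged in all that became complex with one exchanged or complex with two exchanged or complex with three exchanged or complex with four exchanged, at the outlet or at the end, Tuesday's
3. share of complex with one exchanged in all that became complex with one exchanged or complex with two exchanged or complex with three exchanged or complex with four exchanged, at the outlet or at the end, Wednesday's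
4. share of complex with one exchanged in all that became complex with one exchanged or complex with two exchanged or complex with three exchanged or complex with four exchanged, at the outlet or at the end, Sunday's
5. share of complex with one exchanged in all that became complex with one exchanged or complex with two exchanged or complex with three exchanged or complex with four exchanged, at the outlet or at the end, Thursday's

Read the last row of the elm run with that balance, taking complex with four exchanged as negligible, since it was not read. The exchanged groups add up to 0.107 M of leaving ligand, which leaves 0.109 M of starting complex and 0.113 M of incoming ligand.

Now form the exchange quotient, which is complex with one exchanged times leaving ligand, divided by starting complex times incoming ligand: 0.700. If the first exchange has come to rest, this is its equilibrium constant, and the step can be reckoned as a pre-equilibrium.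

Go up one row, to 3.00 min, and the quotient reads 0.495, so by these readings it may still have been climbing there. The last row of the larch run, with twice the ligand, reads 0.699. Both are readings with scatter, but a quotient that holds when the charge changes is one you can use.

Sunday's has the elm recipe, whose last row, at 8.00 min, reads a share of 89.2 %, and Sunday's runs longer, to 12 min, so my reckoning puts Sunday's somewhat below that. Halfway through Wednesday's feed, with half the ligand in, the quotient leaves 0.0449 M of incoming ligand free, less than the 0.113 M reckoned for the last row of the elm run. Over-exchange needs free ligand, so I expect Wednesday's to lead. At the end of Wednesday's feed the first exchange, reckoned by itself, leaves 0.125 M of incoming ligand free.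

The forecast gives 84 % for Tuesday's, 92 % for Wednesday's, 85 % for Sunday's and 38 % for Thursday's, and picks Wednesday's, saying “Slow feeding keeps free ligand low”.

The flask gives 86.4 %, 94.3 %, 85.8 % and 58.4 % in that order, so Wednesday's leads.

    starting complex + incoming ligand ⇌ leaving ligand + complex with one exchanged (K = 0.650, k = 0.0300 M⁻¹ s⁻¹)
    complex with one exchanged + incoming ligand ⇌ leaving ligand + complex with two exchanged (K = 1.10, k = 0.00190 M⁻¹ s⁻¹)
    complex with two exchanged + incoming ligand ⇌ leaving ligand + complex with three exchanged (K = 2.10, k = 0.0370 M⁻¹ s⁻¹)
    complex with three exchanged + incoming ligand ⇌ leaving ligand + complex with four exchanged (K = 4.90, k = 0.00450 M⁻¹ s⁻¹)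

Free incoming ligand in Wednesday's reaches at its highest 0.126 M, against the 0.125 M reckoned from the quotient for the end of the feed. In the neighbouring flask, fed over 12.0 min with 0.37 M of incoming ligand, the same reckoning leaves 0.251 M of it free. That flask holds 0.240 M of free incoming ligand at the end, and its share stands at 88.9 %.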